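The ring (cyclohexenone numbering, C1 carbonyl) is cut into an acetone unit (C6–C1–C2) and a 3-oxo-aldehyde unit (C3–C4–C5). The latter arrives, with the whole side chain, as a methyl 2-deoxy-pyranosid-ulose: the side-chain carbinol oxygen masks the C3 aldehyde as a glycoside, and the axial anomeric methoxy group steers attack on the C5 ketone. In one pot the dianion of dimethyl (2-oxopropyl)phosphonate adds to C5 (C5–C6, carbinol stereocentre), acid opens the glycoside and an intramolecular Horner–Wadsworth–Emmons reaction closes C2=C3. The step exploits the fact that the C5 carbinol of the cyclohexenone ring lies β to both ketones (C1 and side-chain C2′), so that a temporary oxane ring can carry C3, C4, C5 and the side chain.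

Key step: step 4

Assumption: (S)-BINOL/Ti(OiPr)4 is taken to give the (2R)-pyranone 5 from an unbranched aldehyde (the sense of the related allylation); should the sense prove opposite, (R)-BINOL is used and nothing else changes.

Step 1
Reactants: 1 linoleyl alcohol, (9Z,12Z)-octadeca-9,12-dien-1-ol
Product: 2 (9Z,12Z)-octadeca-9,12-dienal
Conditions: Dess–Martin periodinane, CH2Cl2, 0 °C to rt
Reagents that add atoms: none
Why: Dess–Martin oxidation stops cleanly at the aldehyde under neutral conditions that leave the skipped (Z,Z)-diene untouched, and no stereocentre is formed.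

Step 2
Reactants: 2 (9Z,12Z)-octadeca-9,12-dienal; 3 Danishefsky's diene, (E)-1-methoxy-3-(trimethylsilyloxy)buta-1,3-diene
Product: 5 (2R)-2-[(8Z,11Z)-heptadeca-8,11-dien-1-yl]-2,3-dihydro-4H-pyran-4-one, via silylated aldol adduct 4 (not isolated)
Conditions: (S)-BINOL (20 mol%), Ti(OiPr)4 (10 mol%), 4 Å MS, Et2O, −20 °C; then TFA, CH2Cl2, 0 °C
Reagents that add atoms: none
Why: Catalytic enantioselective hetero-Diels–Alder reaction, which with this Lewis acid runs as a Mukaiyama aldol addition followed by acid-induced cyclisation with loss of methanol; the chiral BINOL–titanium complex shields one face of the aldehyde and so sets the single stereocentre (C2, R) that later relays its configuration to C5.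

Step 3
Reactants: 5 (2R)-2-[(8Z,11Z)-heptadeca-8,11-dien-1-yl]-2,3-dihydro-4H-pyran-4-one
Product: 6 (2R,6S)-2-[(8Z,11Z)-heptadeca-8,11-dien-1-yl]-6-methoxyoxan-4-one (methoxy axial, trans to the chain)
Conditions: MeOH, CSA (cat.), 0 °C to rt; Et3N quench
Reagents that add atoms: methanol, CO
Why: Acid-catalysed conjugate (oxa-Michael) addition of methanol to the vinylogous ester gives the ketone acetal, and acid equilibration of the new anomeric centre places the methoxy group axial (anomeric effect), trans to the equatorial chain; any equatorial anomer is separated and re-equilibrated.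

Step 4
Reactants: 6 (2R,6S)-2-[(8Z,11Z)-heptadeca-8,11-dien-1-yl]-6-methoxyoxan-4-one; 7 dimethyl (2-oxopropyl)phosphonate
Product: 10 (5S)-5-hydroxy-5-[(2R,10Z,13Z)-2-hydroxynonadeca-10,13-dien-1-yl]cyclohex-2-en-1-one, via hydroxy ketophosphonate 8 (not isolated), via lactol 9 (not isolated)
Conditions: 7, NaH, THF, 0 °C, then n-BuLi, 0 °C; 6, −78 °C; aq. HCl (1 M, to pH 1), 0 °C to rt; K2CO3 (to pH 10–11), THF–H2O, rt
Reagents that add atoms: none
Why: The γ-carbon of the phosphonate dianion adds to the C4 ketone of 6 (aldol addition, forms C5–C6 of the target), cold aqueous HCl then cleaves the acid-labile 2-deoxy-glycosidic acetal to lactol 9, and K2CO3 deprotonates the β-ketophosphonate, whose carbanion attacks the aldehyde of the open lactol and expels dimethyl phosphate (intramolecular Horner–Wadsworth–Emmons olefination, forms C2=C3). The closest known chemistry is the γ-aldol of β-ketophosphonate dianions with ketones followed by phosphonate cyclisation onto a lactol-masked aldehyde, here run as a one-pot [3+3] annulation. The carbocycle closes in a 6-(enolendo)-exo-trig addition, and the six-membered ring allows only the cis (Z) enone. The only new stereocentre, the C5 carbinol, is set in the aldol stage by the axial anomeric methoxy group of 6, which blocks the axial trajectory so that the nucleophile enters equatorially, cis to the heptadecadienyl chain, as in additions to methyl 2-deoxy-α-glycosid-3-uloses; with the (R) relay centre this is the (S) centre of the target. The step needs carbonyl addition to outrun enolisation and β-elimination of methoxide (secured by −78 °C and the cold acidic quench) and needs the later base to act at the phosphonate carbon only (secured by its far higher acidity, which as the enolate also shields the tertiary aldol from retro-aldol cleavage). Because the C6 arm and the alkyl chain are cis on the former oxane ring, re-addition of the freed side-chain hydroxyl to C3 of the enone would force the chain endo in an oxabicyclo[3.3.1]nonane and should not compete.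

Step 5
Reactants: 10 (5S)-5-hydroxy-5-[(2R,10Z,13Z)-2-hydroxynonadeca-10,13-dien-1-yl]cyclohex-2-en-1-one
Product: 11 (5S)-5-hydroxy-5-[(10Z,13Z)-2-oxononadeca-10,13-dien-1-yl]cyclohex-2-en-1-one (target)
Conditions: Dess–Martin periodinane, pyridine, CH2Cl2, 0 °C
Reagents that add atoms: none
Why: Dess–Martin oxidation of the secondary carbinol, the tertiary C5 hydroxyl being inert, reveals the side-chain ketone under buffered, non-basic conditions that should spare the β-hydroxy ketone arrays and the skipped diene; the relay stereocentre is erased, so 10 must enter this step free of its C5 epimer.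

Compound list
1 | linoleyl alcohol, (9Z,12Z)-octadeca-9,12-dien-1-ol | OCCCCCCCC/C=C\C/C=C\CCCCC | starting material
2 | (9Z,12Z)-octadeca-9,12-dienal | O=CCCCCCCC/C=C\C/C=C\CCCCC | intermediate
3 | Danishefsky's diene, (E)-1-methoxy-3-(trimethylsilyloxy)buta-1,3-diene | CO/C=C/C(=C)O[Si](C)(C)C | starting material
4 | (1E,5R,13Z,16Z)-1-methoxy-5-(trimethylsilyloxy)docosa-1,13,16-trien-3-one | CO/C=C/C(=O)C[C@H](O[Si](C)(C)C)CCCCCCC/C=C\C/C=C\CCCCC | intermediate
5 | (2R)-2-[(8Z,11Z)-heptadeca-8,11-dien-1-yl]-2,3-dihydro-4H-pyran-4-one | O=C1C[C@@H](CCCCCCC/C=C\C/C=C\CCCCC)OC=C1 | intermediate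
6 | (2R,6S)-2-[(8Z,11Z)-heptadeca-8,11-dien-1-yl]-6-methoxyoxan-4-one | O=C1C[C@@H](CCCCCCC/C=C\C/C=C\CCCCC)O[C@H](OC)C1 | intermediate
7 | dimethyl (2-oxopropyl)phosphonate | CC(=O)CP(=O)(OC)OC | starting material
8 | dimethyl (3-{(2R,4R,6S)-2-[(8Z,11Z)-heptadeca-8,11-dien-1-yl]-4-hydroxy-6-methoxyoxan-4-yl}-2-oxopropyl)phosphonate | COP(=O)(OC)CC(=O)C[C@]1(O)C[C@@H](OC)O[C@H](CCCCCCC/C=C\C/C=C\CCCCC)C1 | intermediate
9 | dimethyl (3-{(2R,4R)-2-[(8Z,11Z)-heptadeca-8,11-dien-1-yl]-4,6-dihydroxyoxan-4-yl}-2-oxopropyl)phosphonate (lactol, both anomers) | COP(=O)(OC)CC(=O)C[C@]1(O)CC(O)O[C@H](CCCCCCC/C=C\C/C=C\CCCCC)C1 | intermediate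
10 | (5S)-5-hydroxy-5-[(2R,10Z,13Z)-2-hydroxynonadeca-10,13-dien-1-yl]cyclohex-2-en-1-one | CCCCC/C=C\C/C=C\CCCCCCC[C@@H](O)C[C@@]1(O)CC=CC(=O)C1 | intermediate
11 | (5S)-5-hydroxy-5-[(10Z,13Z)-2-oxononadeca-10,13-dien-1-yl]cyclohex-2-en-1-one | CCCCC/C=C\C/C=C\CCCCCCCC(=O)C[C@@]1(O)CC=CC(=O)C1 | target

Total step count: 5
Longest linear sequence: 5 steps (1 → 2 → 5 → 6 → 10 → 11)

Steps most likely to fail

Step 4 (key step). What may go wrong: proton transfer from ketone 6 to the strongly basic dianion followed by β-elimination of methoxide instead of carbonyl addition, incomplete facial selectivity in the addition, or retro-aldol cleavage and dehydration while the lactol waits to be olefinated. The fallback sets out from 6 and returns at 10; it makes the two bonds separately and closes the ring by metathesis instead of olefination. The lithium enolate of N-methoxy-N-methylacetamide (LiN(iPr)2, THF, −78 °C), which is less basic and should add cleanly to an enolisable ketone from the same equatorial direction, is added to 6 to give the β-hydroxy Weinreb amide F1. Dilute aqueous HCl then gives the lactol F2, and Ph3P=CH2 (THF, 0 °C) methylenates its open aldehyde form to the allyl carbinol F3. Vinylmagnesium bromide (THF, −20 °C, inverse acidic quench) converts the amide into the vinyl ketone F4. Second-generation Grubbs catalyst (CH2Cl2, 40 °C, high dilution) should then close C2=C3 by ring-closing metathesis of the two terminal alkenes and give 10.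

Step 3. What may go wrong: an unfavourable addition equilibrium, competing ketalisation of the ring ketone, or poor control of the anomeric configuration. The fallback sets out from 5 and returns at 6 by a reduce–glycosylate–oxidise detour. Luche reduction (NaBH4, CeCl3·7H2O, MeOH, −78 °C) gives the cis allylic alcohol F5. PPh3·HBr-catalysed addition of methanol to the enol ether (CH2Cl2, rt) gives the axial methyl 2-deoxy-glycoside F6. Dess–Martin oxidation of its secondary alcohol returns ketone 6.

Step 2. What may go wrong: erosion of enantioselectivity through an uncatalysed background reaction, and self-condensation of the enolisable aldehyde under Lewis acid. The fallback sets out from 2 and returns at 5 by a reagent-controlled aldol addition instead of a catalytic cycloaddition. The boron enolate of (E)-4-methoxybut-3-en-2-one (Ipc2BCl, iPr2NEt, Et2O, −78 °C; the antipode of the reagent that gives the (R)-carbinol) is added to 2 and gives, after oxidative work-up, the β-hydroxy enone F7. TFA (CH2Cl2, 0 °C) cyclises it to 5 with loss of methanol.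

Further compounds
F1 | step 4 | 2-{(2R,4R,6S)-2-[(8Z,11Z)-heptadeca-8,11-dien-1-yl]-4-hydroxy-6-methoxyoxan-4-yl}-N-methoxy-N-methylacetamide | CON(C)C(=O)C[C@]1(O)C[C@@H](OC)O[C@H](CCCCCCC/C=C\C/C=C\CCCCC)C1
F2 | step 4 | 2-{(2R,4R)-2-[(8Z,11Z)-heptadeca-8,11-dien-1-yl]-4,6-dihydroxyoxan-4-yl}-N-methoxy-N-methylacetamide (lactol, both anomers) | CON(C)C(=O)C[C@]1(O)CC(O)O[C@H](CCCCCCC/C=C\C/C=C\CCCCC)C1
F3 | step 4 | (3S,5R,13Z,16Z)-3,5-dihydroxy-N-methoxy-N-methyl-3-(prop-2-en-1-yl)docosa-13,16-dienamide | CON(C)C(=O)C[C@](O)(CC=C)C[C@H](O)CCCCCCC/C=C\C/C=C\CCCCC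
F4 | step 4 | (5S,7R,15Z,18Z)-5,7-dihydroxy-5-(prop-2-en-1-yl)tetracosa-1,15,18-trien-3-one | C=CC(=O)C[C@](O)(CC=C)C[C@H](O)CCCCCCC/C=C\C/C=C\CCCCC
F5 | step 3 | (2R,4S)-2-[(8Z,11Z)-heptadeca-8,11-dien-1-yl]-3,4-dihydro-2H-pyran-4-ol | O[C@H]1C[C@@H](CCCCCCC/C=C\C/C=C\CCCCC)OC=C1
F6 | step 3 | (2R,4S,6S)-2-[(8Z,11Z)-heptadeca-8,11-dien-1-yl]-6-methoxyoxan-4-ol | O[C@H]1C[C@@H](CCCCCCC/C=C\C/C=C\CCCCC)O[C@H](OC)C1
F7 | step 2 | (1E,5R,13Z,16Z)-5-hydroxy-1-methoxydocosa-1,13,16-trien-3-one | CO/C=C/C(=O)C[C@H](O)CCCCCCC/C=C\C/C=C\CCCCC
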